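Start with a count: suppose each G that ends as Z or L takes one Q from E, so that an even charge of one equivalent is the zero of the scale. Call the margin m the Q charged beyond one per G, 0.0465 M in the flask, or 5.00 % of its G.

| flask | G | E | remark | time |
|---|---|---|---|---|
| Tuesday's | 0.93 M | 1.5 equiv | run made earlier |  |
| Monday's | 0.93 M | 2.3 equiv | run made earlier |  |
| Thursday's | 0.47 M | 1.05 equiv | run made earlier |  |
| flask | 0.93 M | 1.05 equiv |  | 8.0 d |

| run | time / d | G / % | Z / % | L / % |
|---|---|---|---|---|
| Tuesday's | 0.625 | 48.7 | 15.7 | 0.8 |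
| Tuesday's | 2.08 | 20.4 | 62.5 | 4.3 |
| Tuesday's | 4.00 | 4.1 | 85.2 | 9.5 |
| Tuesday's | 6.00 | 2.3 | 91.7 | 6.7 |
| Tuesday's | 8.00 | 1.1 | 93.3 | 6.9 |
| Monday's | 1.67 | 25.7 | 48.9 | 3.7 |
| Monday's | 3.00 | 9.1 | 77.5 | 4.5 |
| Monday's | 5.00 | 4.2 | 90.2 | 6.5 |
| Monday's | 6.00 | 0.4 | 94.6 | 6.6 |
| Monday's | 8.00 | 0.8 | 92.9 | 6.9 |
| Thursday's | 0.625 | 47.7 | 16.9 | 1.2 |
| Thursday's | 2.08 | 26.5 | 51.6 | 3.0 |
| Thursday's | 4.00 | 15.5 | 67.5 | 2.8 |
| Thursday's | 6.00 | 11.8 | 75.7 | 4.9 |
| Thursday's | 8.00 | 6.0 | 81.0 | 5.1 |

(readings scatter by 1 percentage point)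

- E is a solid; its amount is given per volume of the solution
- at the start none of E is in solution
- the reaction counts as stopped when no species that holds the G changes by six tenths of a point or more over the second half of the time

- why nothing more happens at 8.0 d, or that something still does (for what has run out or reacted, a solid counts together with what of it has only dissolved) (it is still moving / Q has run out first / forward and back rates have come level / all of G has reacted)
- part of the G gone at 8.0 d
- the Z standing at 8.0 d, as a percentage of the G charged
- the L standing at 8.0 d, as a percentage of the G charged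

My own reckoning takes two extremes. With a wide margin, Q stays in excess and G decays roughly exponentially (pseudo-first-order). Tuesday's run, with m = 0.465 M, leans that way and holds G 1.1 %, Z 93.3 % and L 6.9 % at 8.00 d. With m at zero, G and Q fall together and the inverse of G climbs in a line whose slope follows the concentration. Thursday's run lies near that extreme, with the flask's equivalents and half the flask's concentration, and holds G 6.0 %, Z 81.0 % and L 5.1 %.

The flask has less E than Tuesday's run. Its G is more concentrated than Thursday's. So I place the flask between those runs, with conversion from 94.0 % to 98.9 %. Its m is positive, so Q should outlast G. Over the second half G still drops 3 percentage points on Tuesday and 9.5 points on Thursday, so I expect motion at the end.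

The forecast gives it is still moving, with conversion 96 %, Z 85 % and L 6.2 %: “The reaction is still moving, and Q has not run out”.

The flask gives it is still moving, with conversion 95.4 %, Z 86.4 % and L 5.76 %.

    G + Q ⇌ X (K = 1.10 M⁻¹, k = 0.100 M⁻¹ h⁻¹)
    X → L (k = 0.100 h⁻¹)
    G ⇌ D (K = 0.660, k = 0.120 h⁻¹)
    X → Z (k = 1.50 h⁻¹)
    E ⇌ Q, rate k5*(cs5 - [Q]) while solid is left; crystals form when [Q] > cs5 (solubility = 0.760 M, k = 0.0600 h⁻¹)

Left until 80.0 d, the flask holds G 0.0195 % and Q 0.0468 M, level with m. A neighbour charged with 0.260 equiv has m = −0.688 M. The same count allows Z and L together 26.0 % of the G and leaves 74.0 % unturned. At 8.00 d in that neighbour, E stands at 0 % and Q at 1.07 × 10⁻⁴ M, so E is the limiting reagent there. In that neighbour Z and L together reach 26.0 %, while G and D, into which G turns reversibly, hold 74.0 %.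

The runs stem from a simulated flask from invented constants; the scatter is artificial.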